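Retrosynthesis: take off the C8 ester and return C1 to a ketone. Then cut rings A and B together at C3–C4 and C5–C10 (a formal [4+2]). Cut the resulting open chain at C6–C7 (aldol), C8–C9 (allylboration) and C1–C2 (vinyl addition).
Enabling feature: in ring A the C1 oxygen and the formyl-bearing C4 stand 1,4 to each other, and the fusion bond C5–C10 is shared with ring B. Ring A is therefore the retron of a 2-silyloxydiene (C10=C1–C2=C3) and an enal (C4=C5–C15) tied by C6–C9. On the trans-decalin every substituent except the C14 methyl is equatorial.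
Forward: itaconic anhydride (C8, C7, C11–C13) and 4,4-dimethoxybut-2-enal (C6, C5, C4, C15) are joined first, then methallyl (C9, C10, C14, C1) and vinyl (C2, C3) are added. One acid-triggered cascade closes ring B and then ring A from the open chain. Acylation, ketone reduction and unmasking follow.
Stereochemistry: C6 and C7 come from the (S)-benzyloxazolidinone (Evans syn aldol) and C8 from the Ipc2B reagent. C5, C10 and C4 come from the all-equatorial chair of the cascade, and C1 from axial hydride delivery.

Key step: step 14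

Remark: eudesmane numbering (C1–C15) is used for chain and ring atoms; C10 in 15–19 and C1 in 18 are epimer mixtures and the C10=C1 bond of 20 is an E/Z mixture, all erased or reset in steps 13 and 14, so these positions carry no descriptor; the target is taken in the open hydroxy aldehyde/hydroxy acid form that is drawn.

Step 1
Reactants: 1 itaconic anhydride; 2 (S)-4-benzyl-1,3-oxazolidin-2-one
Product: 3 4-[(4S)-4-benzyl-2-oxo-1,3-oxazolidin-3-yl]-2-methylidene-4-oxobutanoic acid
Conditions: 2, n-BuLi, THF, −78 °C; then 1, −78 °C; aq HCl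
Reagents that add atoms: none
Why: N-acylation of a lithiated oxazolidinone by a cyclic anhydride, in which the nucleophile should open itaconic anhydride at the unconjugated, more electrophilic carbonyl (C8) as amines and alcohols do, leaving the conjugated C12 acid free while the low temperature limits migration of the double bond.

Step 2
Reactants: 3 acid imide
Product: 4 tert-butyl 4-[(4S)-4-benzyl-2-oxo-1,3-oxazolidin-3-yl]-2-methylidene-4-oxobutanoate
Conditions: tert-butyl 2,2,2-trichloroacetimidate, CH2Cl2/cyclohexane, rt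
Reagents that add atoms: tert-butyl 2,2,2-trichloroacetimidate, CC(C)(C)OC(=N)C(Cl)(Cl)Cl
Why: Trichloroacetimidate esterification, in which the carboxylic acid itself activates the imidate, installs a bulky ester that should later resist lactonisation by the C6 and C8 oxygens.

Step 3
Reactants: 4 tert-butyl ester imide; 5 (E)-4,4-dimethoxybut-2-enal
Product: 8 tert-butyl (3S,4R,5E)-3-{[(4S)-4-benzyl-2-oxo-1,3-oxazolidin-3-yl]carbonyl}-4-hydroxy-7,7-dimethoxy-2-methylidenehept-5-enoate (6R,7S syn aldol), via boron dienolate 6 (not isolated), via boron aldolate 7 (not isolated)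
Conditions: Bu2BOTf, Et3N, CH2Cl2, −78 to 0 °C; 5, −78 to 0 °C; pH 7 buffer, MeOH, 30% H2O2, 0 °C
Reagents that add atoms: none
Why: Evans syn aldol reaction, in which the Z boron dienolate reacts at its α-carbon C7 through a Zimmerman–Traxler chair on the face away from the benzyl group and so sets 6R and 7S.

Step 4
Reactants: 8 syn aldol
Product: 9 6-O-TBS ether of 8
Conditions: TBSOTf, 2,6-lutidine, CH2Cl2, −78 °C
Reagents that add atoms: tert-butyldimethylsilyl triflate, CC(C)(C)[Si](C)(C)OS(=O)(=O)C(F)(F)F
Why: Silyl triflate silylation of a secondary alcohol, which at −78 °C should be much faster than activation of the acetal and touches no stereocentre.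

Step 5
Reactants: 9 TBS ether imide
Product: 10 tert-butyl (3R,4R,5E)-4-(tert-butyldimethylsilyloxy)-3-(hydroxymethyl)-7,7-dimethoxy-2-methylidenehept-5-enoate
Conditions: LiBH4, MeOH (1 equiv), Et2O, 0 °C
Reagents that add atoms: none
Why: Reductive removal of the oxazolidinone auxiliary, in which borohydride attacks the activated exocyclic imide carbonyl in preference to the hindered conjugated tert-butyl ester and frees the auxiliary for recovery.

Step 6
Reactants: 10 primary alcohol
Product: 11 tert-butyl (3S,4R,5E)-4-(tert-butyldimethylsilyloxy)-3-formyl-7,7-dimethoxy-2-methylidenehept-5-enoate (C8 aldehyde)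
Conditions: Dess–Martin periodinane, NaHCO3, CH2Cl2, 0 °C; used crude
Reagents that add atoms: none
Why: Dess–Martin oxidation under bicarbonate buffer should give the β,γ-unsaturated aldehyde without a base strong enough to epimerise C7 or to move the C11=C13 double bond.

Step 7
Reactants: 11 C8 aldehyde
Product: 13 (6R,7R,8S)-homoallylic alcohol with the all-syn C6–C8 triad and the chain C9H2–C10(CH3)=C1H2, via borinate ester 12 (not isolated)
Conditions: preformed (−)-Ipc2B–CH2C(CH3)=CH2 (from (+)-α-pinene), Et2O, −78 °C; then HOCH2CH2NH2, rt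
Reagents that add atoms: (−)-B-methallyldiisopinocampheylborane, CC(=C)CB([C@@H]1C[C@@H]2C[C@H]([C@H]1C)C2(C)C)[C@@H]1C[C@@H]2C[C@H]([C@H]1C)C2(C)C
Why: Brown asymmetric allylboration, whose closed chair transition state delivers the methallyl group to the Si face of the aldehyde and sets 8S under reagent control, while the neutral cold conditions spare C7 and the acrylate.

Step 8
Reactants: 13 homoallylic alcohol
Product: 14 8-O-TES ether of 13
Conditions: TESCl, imidazole, DMF, 0 °C to rt
Reagents that add atoms: chlorotriethylsilane, CC[Si](Cl)(CC)CC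
Why: Standard silyl ether formation that marks O8 with a group more labile than the TBS group on O6, so that the two oxygens stay distinguishable.

Step 9
Reactants: 14 bis-silyl ether
Product: 16 C1 primary alcohol (chain end C9H2–C10H(CH3)–C1H2OH), via B-alkyl-9-BBN adduct 15 (not isolated)
Conditions: 9-BBN, THF, 0 °C to rt; then 30% H2O2, aq NaOAc, 0 °C
Reagents that add atoms: hydrogen peroxide, OO
Why: Hydroboration–oxidation, in which 9-BBN should select the only electron-rich 1,1-disubstituted alkene over the electron-poor acrylate and the hindered 1,2-disubstituted alkene, with C10 formed as an inconsequential epimer mixture.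

Step 10
Reactants: 16 C1 primary alcohol
Product: 17 C1 aldehyde
Conditions: Dess–Martin periodinane, NaHCO3, CH2Cl2, 0 °C
Reagents that add atoms: none
Why: Dess–Martin oxidation, a neutral method that leaves the acetal, both silyl ethers and the acrylate alone.

Step 11
Reactants: 17 C1 aldehyde
Product: 18 C1 vinyl carbinol
Conditions: CH2=CHMgBr, THF, −78 °C; aq NH4Cl
Reagents that add atoms: vinylmagnesium bromide, C=C[Mg]Br
Why: Grignard 1,2-addition, for which the aldehyde is far more reactive at −78 °C than the tert-butyl acrylate, and the new C1 centre is removed in the next step.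

Step 12
Reactants: 18 vinyl carbinol
Product: 19 vinyl ketone (C10H(CH3)–C1(=O)–C2H=C3H2)
Conditions: Dess–Martin periodinane, NaHCO3, CH2Cl2, 0 °C
Reagents that add atoms: none
Why: Dess–Martin oxidation of an allylic alcohol should give the sensitive vinyl ketone under neutral conditions.

Step 13
Reactants: 19 vinyl ketone
Product: 20 2-silyloxydiene (C10(CH3)=C1(OTBS)–C2H=C3H2), E/Z mixture
Conditions: TBSOTf, Et3N (excess), Et2O/CH2Cl2, −78 to 0 °C; Et3N-deactivated silica
Reagents that add atoms: tert-butyldimethylsilyl triflate, CC(C)(C)[Si](C)(C)OS(=O)(=O)C(F)(F)F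
Why: Soft enolisation with silyl triflate and amine is regiospecific because C10–H is the only enolisable position of the vinyl ketone, and the excess amine should keep the acetal from ionising.

Step 14
Reactants: 20 2-silyloxydiene acetal
Product: 22 tert-butyl 6α-(tert-butyldimethylsilyloxy)-8α-hydroxy-15,15-dimethoxy-1-oxo-4βH,5αH,7αH-eudesm-11(13)-en-12-oate, via silyl enol ether cycloadduct 21 (not isolated)
Conditions: TMSOTf (0.2 equiv), 2,6-di-tert-butyl-4-methylpyridine, CH2Cl2 (high dilution), −78 °C; then pyridine, HF·pyridine, THF, 0 °C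
Reagents that add atoms: none
Why: Catalytic TMSOTf ionises the acetal to the E-vinyl oxocarbenium ion, the enol silane carbon C10 adds to C5 (Mukaiyama–Michael addition, 6-exo-trig, ring B), the methyl enol ether carbon C4 so created adds to C3 of the silyloxyallyl cation (6-endo-trig, ring A, the C3–C4 bond), and Me3SiOMe returns methoxide to C15 and regenerates TMSOTf. The closest known reaction types are the acetal-initiated ionic Diels–Alder reaction and the silyl-triflate-promoted intramolecular double Michael reaction, and the polarity is matched because the nucleophilic diene terminus C10 meets the β-carbon C5 so that the C1 oxygen ends 1,4 to C4. C5 and C10 are controlled by the C6–C8 triad through a chair-like C6–C9 tether in which the C6 silyloxy group, the C7 acrylate, the C8 silyloxy group, the C4 arm on C5 and the bulky C1 unit on C10 are all equatorial and only the small C14 methyl is axial, which gives the trans-decalin with 5α-H and 10β-CH3, and both enol ether geometries converge on it because the first bond forms in an open transition state and C10–C1 then rotates freely. C4 is controlled in the second closure by the axial C14 methyl, which drives C15 into the equatorial sector, and an axial epimer could still be equilibrated at the aldehyde stage. The step needs 1,4- rather than 1,2-attack on the oxocarbenium ion, secured by ring size (six against eight members), and reaction at the acetal rather than at the tert-butyl acrylate, secured because only the acetal is ionised at −78 °C while the hindered pyridine removes stray acid. Pyridine-buffered HF then cleaves the enol silane and the TES ether but not the hindered C6 TBS ether, which unmasks the C1 ketone and the C8 hydroxyl in the same flask.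

Step 15
Reactants: 23 ethyl 2-(hydroxymethyl)acrylate
Product: 24 ethyl 2-[(tert-butyldimethylsilyloxy)methyl]acrylate
Conditions: TBSCl, imidazole, CH2Cl2, 0 °C to rt
Reagents that add atoms: tert-butyldimethylsilyl chloride, CC(C)(C)[Si](C)(C)Cl
Why: Standard silyl ether formation on a primary allylic alcohol.

Step 16
Reactants: 24 silyl ether ester
Product: 25 2-[(tert-butyldimethylsilyloxy)methyl]acrylic acid
Conditions: LiOH, THF/H2O, 0 °C to rt; aq HCl to pH 4
Reagents that add atoms: lithium hydroxide, [Li+].[OH-]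
Why: Ester saponification, which the primary TBS ether tolerates and in which the α-substituted acrylate is a poor Michael acceptor for hydroxide.

Step 17
Reactants: 22 keto alcohol; 25 side-chain acid
Product: 27 8α-{2-[(tert-butyldimethylsilyloxy)methyl]acryloyloxy} derivative of 22, via mixed anhydride 26 (not isolated)
Conditions: 25, 2,4,6-trichlorobenzoyl chloride, Et3N, toluene, rt; then 22, DMAP, rt
Reagents that add atoms: none
Why: Yamaguchi esterification meets a single free hydroxyl (equatorial O8), because O6 is silylated and C1 is still a ketone, so no site selectivity is needed.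

Step 18
Reactants: 27 keto diester
Product: 28 1β-alcohol of 27
Conditions: NaBH4, CeCl3·7H2O, MeOH, −78 to −40 °C
Reagents that add atoms: none
Why: Luche reduction, in which hydride enters C1 along the axial α trajectory because the β face is screened by the axial C14 methyl, gives the equatorial 1β-alcohol, while CeCl3 suppresses conjugate reduction of both acrylates and C15 stays masked.

Step 19
Reactants: 28 1β-alcohol
Product: 30 1β-(trimethylsilyloxy)-6α-(tert-butyldimethylsilyloxy)-8α-{2-[(tert-butyldimethylsilyloxy)methyl]acryloyloxy}-15-oxo-4βH,5αH,7αH-eudesm-11(13)-en-12-oic acid, via lutidinium salt 29 (not isolated)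
Conditions: TMSOTf (excess), 2,6-lutidine, CH2Cl2, 0 °C to rt; then H2O
Reagents that add atoms: trimethylsilyl triflate, C[Si](C)(C)OS(=O)(=O)C(F)(F)F; water, O
Why: Silyl triflate/2,6-lutidine deprotection turns the tert-butyl ester into a silyl ester with loss of isobutene and the acetal, through its lutidinium salt, into the aldehyde on addition of water, all without protic acid, so that the TBS ethers stay, O6 cannot lactonise, and the C1 hydroxyl is silylated in passing.

Step 20
Reactants: 30 silylated aldehyde acid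
Product: 31 1β,6α-dihydroxy-8α-[2-(hydroxymethyl)acryloyloxy]-15-oxo-4βH,5αH,7αH-eudesm-11(13)-en-12-oic acid (target)
Conditions: Et3N·3HF, Et3N, MeCN, rt; pH 5 buffer, extraction
Reagents that add atoms: none
Why: Fluoride desilylation under amine buffering keeps C12 as its unreactive ammonium carboxylate while the C6 hydroxyl is freed, which should hold back lactonisation, and the equatorial C4 formyl group is the thermodynamic epimer and so is not at risk from enolisation.

Compound list
1 | itaconic anhydride | C=C1CC(=O)OC1=O | starting material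
2 | (S)-4-benzyl-1,3-oxazolidin-2-one | O=C1N[C@@H](Cc2ccccc2)CO1 | starting material
3 | 4-[(4S)-4-benzyl-2-oxo-1,3-oxazolidin-3-yl]-2-methylidene-4-oxobutanoic acid | C=C(CC(=O)N1[C@@H](Cc2ccccc2)COC1=O)C(=O)O | intermediate
4 | tert-butyl ester of 3 | C=C(CC(=O)N1[C@@H](Cc2ccccc2)COC1=O)C(=O)OC(C)(C)C | intermediate
5 | (E)-4,4-dimethoxybut-2-enal | COC(OC)/C=C/C=O | starting material
6 | (Z)-di-n-butylboron dienolate of 4 | CCCCB(CCCC)O/C(=C\C(=C)C(=O)OC(C)(C)C)N1[C@@H](Cc2ccccc2)COC1=O | intermediate
7 | di-n-butylboron aldolate of 8 | COC(OC)/C=C/[C@@H](OB(CCCC)CCCC)[C@H](C(=C)C(=O)OC(C)(C)C)C(=O)N1[C@@H](Cc2ccccc2)COC1=O | intermediate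
8 | (6R,7S) syn aldol | COC(OC)/C=C/[C@@H](O)[C@H](C(=C)C(=O)OC(C)(C)C)C(=O)N1[C@@H](Cc2ccccc2)COC1=O | intermediate
9 | 6-O-TBS ether of 8 | COC(OC)/C=C/[C@@H](O[Si](C)(C)C(C)(C)C)[C@H](C(=C)C(=O)OC(C)(C)C)C(=O)N1[C@@H](Cc2ccccc2)COC1=O | intermediate
10 | (6R,7R) C8 primary alcohol | COC(OC)/C=C/[C@@H](O[Si](C)(C)C(C)(C)C)[C@H](C(=C)C(=O)OC(C)(C)C)CO | intermediate
11 | (6R,7S) C8 aldehyde | COC(OC)/C=C/[C@@H](O[Si](C)(C)C(C)(C)C)[C@H](C(=C)C(=O)OC(C)(C)C)C=O | intermediate
12 | diisopinocampheylborinate of 13 | COC(OC)/C=C/[C@@H](O[Si](C)(C)C(C)(C)C)[C@H](C(=C)C(=O)OC(C)(C)C)[C@@H](OB([C@@H]1C[C@@H]2C[C@H]([C@H]1C)C2(C)C)[C@@H]1C[C@@H]2C[C@H]([C@H]1C)C2(C)C)CC(C)=C | intermediate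
13 | (6R,7R,8S) homoallylic alcohol | COC(OC)/C=C/[C@@H](O[Si](C)(C)C(C)(C)C)[C@H](C(=C)C(=O)OC(C)(C)C)[C@@H](O)CC(C)=C | intermediate
14 | 8-O-TES ether of 13 | COC(OC)/C=C/[C@@H](O[Si](C)(C)C(C)(C)C)[C@H](C(=C)C(=O)OC(C)(C)C)[C@@H](O[Si](CC)(CC)CC)CC(C)=C | intermediate
15 | B-alkyl-9-BBN adduct of 14 (boron on C1) | COC(OC)/C=C/[C@@H](O[Si](C)(C)C(C)(C)C)[C@H](C(=C)C(=O)OC(C)(C)C)[C@@H](O[Si](CC)(CC)CC)CC(C)CB1C2CCCC1CCC2 | intermediate
16 | C1 primary alcohol | COC(OC)/C=C/[C@@H](O[Si](C)(C)C(C)(C)C)[C@H](C(=C)C(=O)OC(C)(C)C)[C@@H](O[Si](CC)(CC)CC)CC(C)CO | intermediate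
17 | C1 aldehyde | COC(OC)/C=C/[C@@H](O[Si](C)(C)C(C)(C)C)[C@H](C(=C)C(=O)OC(C)(C)C)[C@@H](O[Si](CC)(CC)CC)CC(C)C=O | intermediate
18 | C1 vinyl carbinol | COC(OC)/C=C/[C@@H](O[Si](C)(C)C(C)(C)C)[C@H](C(=C)C(=O)OC(C)(C)C)[C@@H](O[Si](CC)(CC)CC)CC(C)C(O)C=C | intermediate
19 | vinyl ketone | COC(OC)/C=C/[C@@H](O[Si](C)(C)C(C)(C)C)[C@H](C(=C)C(=O)OC(C)(C)C)[C@@H](O[Si](CC)(CC)CC)CC(C)C(=O)C=C | intermediate
20 | 2-silyloxydiene acetal (E/Z mixture at C10=C1) | COC(OC)/C=C/[C@@H](O[Si](C)(C)C(C)(C)C)[C@H](C(=C)C(=O)OC(C)(C)C)[C@@H](O[Si](CC)(CC)CC)CC(C)=C(O[Si](C)(C)C(C)(C)C)C=C | intermediate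
21 | trans-decalin cycloadduct (C1=C2 TBS enol ether, 8α-OTES, 6α-OTBS, 4α-CH(OMe)2) | CC[Si](CC)(CC)O[C@H]1C[C@]2(C)[C@@H]([C@@H](O[Si](C)(C)C(C)(C)C)[C@@H]1C(=C)C(=O)OC(C)(C)C)[C@H](C(OC)OC)CC=C2O[Si](C)(C)C(C)(C)C | intermediate
22 | 1-oxo-8α-hydroxy decalin | O[C@H]1C[C@]2(C)[C@@H]([C@@H](O[Si](C)(C)C(C)(C)C)[C@@H]1C(=C)C(=O)OC(C)(C)C)[C@H](C(OC)OC)CCC2=O | intermediate
23 | ethyl 2-(hydroxymethyl)acrylate | C=C(CO)C(=O)OCC | starting material
24 | ethyl 2-[(tert-butyldimethylsilyloxy)methyl]acrylate | C=C(CO[Si](C)(C)C(C)(C)C)C(=O)OCC | intermediate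
25 | 2-[(tert-butyldimethylsilyloxy)methyl]acrylic acid | C=C(CO[Si](C)(C)C(C)(C)C)C(=O)O | intermediate
26 | mixed anhydride of 25 and 2,4,6-trichlorobenzoic acid | C=C(CO[Si](C)(C)C(C)(C)C)C(=O)OC(=O)c1c(Cl)cc(Cl)cc1Cl | intermediate
27 | 8α-acyloxy-1-oxo decalin | C=C(CO[Si](C)(C)C(C)(C)C)C(=O)O[C@H]1C[C@]2(C)[C@@H]([C@@H](O[Si](C)(C)C(C)(C)C)[C@@H]1C(=C)C(=O)OC(C)(C)C)[C@H](C(OC)OC)CCC2=O | intermediate
28 | 1β-alcohol | C=C(CO[Si](C)(C)C(C)(C)C)C(=O)O[C@H]1C[C@]2(C)[C@@H]([C@@H](O[Si](C)(C)C(C)(C)C)[C@@H]1C(=C)C(=O)OC(C)(C)C)[C@H](C(OC)OC)CC[C@H]2O | intermediate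
29 | C15 methoxy-lutidinium triflate, C12 TMS ester, 1β-OTMS | C=C(CO[Si](C)(C)C(C)(C)C)C(=O)O[C@H]1C[C@]2(C)[C@@H]([C@@H](O[Si](C)(C)C(C)(C)C)[C@@H]1C(=C)C(=O)O[Si](C)(C)C)[C@H](C(OC)[n+]3c(C)cccc3C)CC[C@H]2O[Si](C)(C)C.[O-]S(=O)(=O)C(F)(F)F | intermediate
30 | silylated aldehyde acid | C=C(CO[Si](C)(C)C(C)(C)C)C(=O)O[C@H]1C[C@]2(C)[C@@H]([C@@H](O[Si](C)(C)C(C)(C)C)[C@@H]1C(=C)C(=O)O)[C@H](C=O)CC[C@H]2O[Si](C)(C)C | intermediate
31 | CNP0599450.1 | C=C(CO)C(=O)O[C@H]1C[C@]2(C)[C@@H]([C@@H](O)[C@@H]1C(=C)C(=O)O)[C@H](C=O)CC[C@H]2O | target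

Total steps: 20. Longest linear sequence: 18 steps (1–14 and 17–20).

Steps most likely to fail

Step 14.
- What may go wrong: after ionisation the allyl-type cation may lose its E geometry and be captured by the C6 oxygen with loss of the silyl group (dihydrofuran and furan formation). The dienol ether may be protodesilylated. Face selectivity at C10 may be poor, because the first bond forms in an open transition state.
- Fallback (from 20, back at 22): a concerted cycloaddition of the neutral enal in place of the cationic cascade. Limited TESOTf and excess 2,6-lutidine (CH2Cl2, 0 °C, then H2O) would convert the acetal through its lutidinium salt into the free trienal F1. The excess base intercepts the oxocarbenium ion, and the tert-butyl ester should survive the short exposure. Me2AlCl (CH2Cl2, −78 °C) would then bring about an endo-selective intramolecular Diels–Alder reaction to the aldehyde cycloadduct F2. HC(OMe)3, MeOH and catalytic PPTS would restore the acetal and methanolyse the enol silane and the TES ether, which gives 22.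

Step 3.
- What may go wrong: the itaconate double bond may migrate into conjugation under base. The dienolate may react at its γ- rather than its α-carbon. Retro-aldol cleavage or lactonisation may occur during the oxidative work-up.
- Fallback (from 2 and 5, back at 9): carry C11–C13 as a plain isopropenyl group and oxidise C12 afterwards.
  - 2 would be acylated (n-BuLi, 3-methylbut-2-enoyl chloride) to the senecioyl imide F3.
  - The deconjugative Evans syn aldol reaction (Bu2BOTf, Et3N, then 5) would give the α-isopropenyl aldol F4.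
  - TBSOTf and 2,6-lutidine would give the silyl ether F5.
  - Allylic oxidation of the isopropenyl methyl group (catalytic SeO2, t-BuOOH, then Dess–Martin periodinane to converge alcohol and aldehyde) would give the 2-substituted acrolein F6.
  - Pinnick oxidation (NaClO2, NaH2PO4, 2-methylbut-2-ene) would give the acrylic acid F7.
  - tert-Butyl 2,2,2-trichloroacetimidate would then give 9.

Step 20.
- What may go wrong: the hindered C6 silyl ether may cleave slowly, and the freed C6 hydroxyl may close onto the C12 carboxyl group (lactonisation) when the carboxylate is acidified and the product is isolated.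
- Fallback (from 30, back at 31): release the acid last, under neutral conditions, from an allyl ester. 30 would be alkylated (allyl bromide, KHCO3, DMF) to the allyl ester F8. Et3N·3HF (MeCN) would remove the three silyl groups to give the triol allyl ester F9. Deallylation by zerovalent palladium (Pd(PPh3)4, PhSiH3, CH2Cl2, rt; water) would then give 31 without any contact with aqueous acid.

Further compounds
F1 | step 14 | (6R,7R,8S) free trienal (C15 enal analogue of 20) | O=C/C=C/[C@@H](O[Si](C)(C)C(C)(C)C)[C@H](C(=C)C(=O)OC(C)(C)C)[C@@H](O[Si](CC)(CC)CC)CC(C)=C(O[Si](C)(C)C(C)(C)C)C=C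
F2 | step 14 | aldehyde cycloadduct (15-oxo analogue of 21) | CC[Si](CC)(CC)O[C@H]1C[C@]2(C)[C@@H]([C@@H](O[Si](C)(C)C(C)(C)C)[C@@H]1C(=C)C(=O)OC(C)(C)C)[C@H](C=O)CC=C2O[Si](C)(C)C(C)(C)C
F3 | step 3 | (S)-4-benzyl-3-(3-methylbut-2-enoyl)-1,3-oxazolidin-2-one | CC(C)=CC(=O)N1[C@@H](Cc2ccccc2)COC1=O
F4 | step 3 | (6R,7S) α-isopropenyl syn aldol | COC(OC)/C=C/[C@@H](O)[C@H](C(C)=C)C(=O)N1[C@@H](Cc2ccccc2)COC1=O
F5 | step 3 | 6-O-TBS ether of F4 | COC(OC)/C=C/[C@@H](O[Si](C)(C)C(C)(C)C)[C@H](C(C)=C)C(=O)N1[C@@H](Cc2ccccc2)COC1=O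
F6 | step 3 | C12 aldehyde (2-substituted acrolein) | COC(OC)/C=C/[C@@H](O[Si](C)(C)C(C)(C)C)[C@H](C(=C)C=O)C(=O)N1[C@@H](Cc2ccccc2)COC1=O
F7 | step 3 | C12 acrylic acid | COC(OC)/C=C/[C@@H](O[Si](C)(C)C(C)(C)C)[C@H](C(=C)C(=O)O)C(=O)N1[C@@H](Cc2ccccc2)COC1=O
F8 | step 20 | allyl ester of 30 | C=C(CO[Si](C)(C)C(C)(C)C)C(=O)O[C@H]1C[C@]2(C)[C@@H]([C@@H](O[Si](C)(C)C(C)(C)C)[C@@H]1C(=C)C(=O)OCC=C)[C@H](C=O)CC[C@H]2O[Si](C)(C)C
F9 | step 20 | allyl ester of 31 | C=C(CO)C(=O)O[C@H]1C[C@]2(C)[C@@H]([C@@H](O)[C@@H]1C(=C)C(=O)OCC=C)[C@H](C=O)CC[C@H]2O
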